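## Structural features

The target is a cyclohexene (C5–C10) fused across C7–C8 to an α-methylene-γ-butyrolactone (C8–O–C12(=O)–C11(=C13H2)–C7), and the ring fusion is trans. The carbocycle holds a tetrasubstituted C5=C10 alkene. C5 carries the (S)-configured C4 of a 5-hydroxypentan-2-yl chain (C4 to C1), and C10 carries the methacryloyloxymethyl carbon C14. C6 (acetoxy), C7 and C8 are contiguous stereocentres: the C6 oxygen is cis to the C7–C11 bond, and the C7–C11 bond is trans to the C8 oxygen. C4 lies outside the ring and is separated from them by the alkene. Fragile elements are two Michael acceptors (the methylene lactone and the methacrylate), a secondary allylic acetate at C6 that can ionise or eliminate, and three different esters beside one free primary alcohol. The real difficulty is to set C6–C8 in the right absolute sense relative to the independently fixed C4 while building a fully substituted ring alkene, without letting a β-acyloxy carbonyl array eliminate. The key step uses the fact that C6, C7 and C8 sit directly across the six-membered ring from C5=C10. This is the retron of a [4+2] cycloaddition with C6=C5–C10=C9 as diene and C7=C8 as dienophile, where an acetyl group on C7 (future C11 and C13) and a boron on C8 (future lactone oxygen) hold the lactone in latent form.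

## Logic of the disconnections

25 ⇒ 24. The O–Si bond at C1 is restored. The free primary alcohol is unmasked last so that it never competes with the C14 oxygen for the methacryloyl group. The gain is one fewer nucleophile in the end-game. The demand is a fluoride source that spares an acetate, a methacrylate and a methylene lactone.

24 ⇒ 23. The acyl C–O bond between C14–O and the methacryloyl carbon is cut. The polymerisable acrylate is introduced only after all metal- and base-mediated steps. The gain is removal of one Michael acceptor. The demand is an acylation faster than acetyl migration from the C6 oxygen to the C14 oxygen.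

23 ⇒ 22. The C14 hydroxyl is returned to its 4-methoxybenzyl ether (benzylic C–O bond). This gives an oxygen at C14 that is orthogonal to the silyl ether and to the acetate. The demand is an oxidative cleavage that leaves the electron-poor alkenes and the ring alkene alone.

22 ⇒ 21. The O–C12 and C12–C11 bonds are cut, which removes one molecule of carbon monoxide. The lactone ring and its exocyclic alkene then come from a C8 alcohol and a C11 alkenyl triflate in a single operation. The gain is loss of a ring and a Michael acceptor. The demand is that zerovalent palladium inserts into the C11–O triflate bond faster than it ionises the C6 allylic acetate, and that the trans-fused acyl-palladium alkoxide closes.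

21 ⇒ 20. The C8–O bond is traced back to a C8–B bond. Oxidation of a secondary alkylboronate is stereoretentive, so the C8 configuration is that of the boronate. The demand is an oxidant mild enough for the acetate and the alkenyl triflate.

20 ⇒ 19. The C11–O(triflate) bond is cut back to the C11 carbonyl of a methyl ketone. The gain is a substituent (acetyl) that is also the activating group of a dienophile. The demand is kinetic deprotonation at C13 and not at C7, because a C7 enolate would expel the C6 acetate.

19 ⇒ 15 + 18. The C6–C7 and C8–C9 bonds are cut. The cut removes the ring and all three ring stereocentres at once and leaves two achiral π-systems plus the C4 centre. The demand is ortho regiochemistry, endo topology and addition to a single face of C7=C8, under catalyst control.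

18 ⇒ 17 ⇒ 16. The ketone is returned to a secondary carbinol and the C8–B bond is cut back to a terminal alkyne C–H. Both steps are reliable, and the (E)-geometry comes from syn addition across the alkyne. The demand is β-regioselective borylation next to a free hydroxyl.

15 ⇒ 11 + 14, and 14 ⇒ 12 + 13. The C10–C14 bond is cut (sp2–sp3). The protected oxymethyl group is attached last, so the diene is assembled under neutral conditions from a dienyl triflate. The ether C–O bond of 14 is cut to an alcohol and an iodomethylstannane. The demand is transfer of the alkoxymethyl group from tin in preference to butyl.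

11 ⇒ 10 ⇒ 9. The O–S bond at C10 and the O–acyl bond at C6 are cut. The ketone of 10 has only one enolisable position, so no regiochemical question arises. The enol acetate geometry is set on the push–pull system 10, where the E isomer is favoured. The demand is that the C5=C6 geometry survives the two later steps.

9 ⇒ 5 + 6. The C5–C10 bond is cut, α to the aldehyde. C5 is the only α-carbon of 5. The gain is a two-carbon acyl donor and a linear aldehyde. The demand is C-acylation without self-condensation of the aldehyde.

5 ⇒ 4 ⇒ 3 ⇒ 1. The silyl ether and the aldehyde are unmasked, and the C1 alcohol is traced to oxidative cleavage of the C=C bond of 1. The C4 stereocentre is taken from the chiral pool without change. The demand is differentiation of the two chain termini, achieved by masking the aldehyde before the alkene is cleaved.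

## Other disconnections considered

Alternative 1: The lactone is cut last at O–C12 and C12–C11, which leaves the trans ethynyl carbinol A2. In the forward sense, divalent palladium (PdCl2 with SnCl2 and PPh3) under carbon monoxide would turn the C8 hydroxyl into an alkoxycarbonyl-palladium species. This would add across the C7 alkyne, and protonolysis would release the silyl ether A1, one desilylation from the target.
- In its favour: the step is redox-neutral and needs no strong base, and trans-2-ethynyl cycloalkanols are well-suited substrates for this cyclocarbonylation. The acetate and the methacrylate can already be in place.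
- Against it here: it forms only the lactone. The carbocycle, its tetrasubstituted alkene and the C6/C7/C8 array of A2 must come from elsewhere. Putting an ethynyl group on C7, trans to the C8 oxygen and next to the acetoxy-bearing C6, is a regiochemical problem of its own.
- Comparison: both plans close the same ring by palladium-mediated carbonylation, so they are equal in the bonds formed at that stage. Alternative 1 is the better on functional-group safety there, because it needs no enolate next to the C6 acetate. It is also better on steps after lactonisation. The chosen plan is stronger in structure and step economy overall, because its cycloaddition delivers the ring, the alkene and three stereocentres that Alternative 1 leaves unsolved.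

Alternative 2: The ring is cut at C5–C6 and C9–C10. Zerovalent nickel (Ni(cod)2 with PCy3) would couple the carbonyl carbon of the trans-2,3-disubstituted cyclobutanone A4 oxidatively with the silyl alkyne A5. β-Carbon elimination would open the C6–C9 bond, and reductive elimination would give the cyclohexenone A3.
- In its favour: two ring bonds and the tetrasubstituted alkene form together. The silyl group should steer the chain-bearing alkyne carbon to C6 and leaves a handle on C10. The C7/C8 trans pair is fixed beforehand in a small ring.
- Against it here: A5 is branched at the propargylic carbon and capped by silicon, so the oxidative cyclisation should be slow. The β-carbon elimination must choose C6–C9 over C6–C7. A3 still lacks the C6 stereocentre, C14, the lactone and C13. That means a diastereoselective reduction, conversion of a β-silyl enone carbon into a hydroxymethyl-bearing carbon, benzyl ether cleavage beside alkenes, lactonisation and methylenation.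
- Comparison: Alternative 2 equals the chosen plan in the number of ring bonds made. It is the better in one respect: the ring-forming step needs no facial selection, because C7 and C8 are carried in. The chosen plan creates three stereocentres against none and rests on a pericyclic pathway that is less sensitive to steric inhibition of organometallic elementary steps. Its route after the key step is clearly shorter.

Alternative 3: The ring is cut at C8–C9 and at the C5=C10 double bond. With Cs2CO3 the nitronate of the γ-nitro ketone A7 would add to the phosphonoacrylate A8, and the resulting phosphonate anion would olefinate the C5 ketone intramolecularly to give the cyclohexenecarboxylate A6.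
- In its favour: the cascade is free of transition metals. The intramolecular olefination is a sound way to a tetrasubstituted alkene. The ester arrives on C10 as a precursor of C14, and the nitro group on C8 can settle in the equatorial position under thermodynamic control.
- Against it here: the C5 ketone of A7 is flanked by the branched C4 and the alkoxy-bearing C6, so olefination competes with epimerisation at C6 and with retro-Michael loss. A6 still needs nitro-to-hydroxyl conversion with the correct configuration, ester reduction, exchange of the C6 ether for an acetate, oxidation of the C7 side chain, lactonisation and introduction of C13. A7 needs its own stereocontrolled synthesis of C6 and C7.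
- Comparison: Alternative 3 is the equal or the better on robustness of the alkene-forming event and on avoiding catalyst-controlled selectivity at C8. The chosen plan sets C6, C7 and C8 in one step, carries C11 and C13 from the outset, and needs fewer redox and protecting-group operations afterwards.

Key step: step 11

Remarks on the chemistry (assumptions):
- The C1 hydroxyl is carried as a tert-butyldiphenylsilyl ether in preference to a more acid-labile silyl ether. It has to outlast aqueous acid in steps 3 and 4 and a Brønsted-acidic catalyst in step 11.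
- The dienophile is made by alkyne borylation and oxidation, not by cross-metathesis of two electron-poor alkenes, which is judged unreliable.
- The oxazaborolidinium enantiomer that binds the enone so as to expose the re face of C7 is the one used.
- (S)-Citronellal, tributyl(iodomethyl)stannane, but-3-yn-2-ol and the oxazaborolidine are taken as commercial.

## Route

Step 1
Reactants: 1 (S)-citronellal
Product: 3 (4S)-6,6-dimethoxy-4-methylhexan-1-ol, via (S)-citronellal dimethyl acetal 2 (not isolated)
Conditions: HC(OMe)3, PPTS (cat.), MeOH, rt; NaHCO3; O3, CH2Cl2/MeOH, −78 °C; NaBH4, −78 °C → rt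
Reagents that add atoms: trimethyl orthoformate (COC(OC)OC); ozone ([O-][O+]=O)
Why: Acid-catalysed acetalisation masks the aldehyde, ozonolysis then cleaves the only alkene, and borohydride reduces the peroxidic intermediates to the primary alcohol in the same flask. The C4 stereocentre is β to both termini and is not touched.

Step 2
Reactants: 3 (4S)-6,6-dimethoxy-4-methylhexan-1-ol
Product: 4 tert-butyl{[(4S)-6,6-dimethoxy-4-methylhexyl]oxy}diphenylsilane
Conditions: TBDPSCl, imidazole, CH2Cl2, 0 °C → rt
Reagents that add atoms: tert-butyl(chloro)diphenylsilane (CC(C)(C)[Si](Cl)(c1ccccc1)c1ccccc1)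
Why: Routine silylation of a primary alcohol; the bulky diphenylsilyl ether should survive the aqueous acid of steps 3 and 4 and the acidic catalyst of step 11.

Step 3
Reactants: 4 tert-butyl{[(4S)-6,6-dimethoxy-4-methylhexyl]oxy}diphenylsilane
Product: 5 (3S)-6-[(tert-butyldiphenylsilyl)oxy]-3-methylhexanal
Conditions: PPTS (cat.), acetone/H2O, 50 °C
Reagents that add atoms: water (O)
Why: Mild acid-catalysed acetal hydrolysis releases the aldehyde while the silyl ether is stable; the stereocentre is β to the carbonyl and cannot epimerise.

Step 4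
Reactants: 5 (3S)-6-[(tert-butyldiphenylsilyl)oxy]-3-methylhexanal; 6 acetyl chloride
Product: 9 (3Z)-4-hydroxy-3-[(2S)-5-[(tert-butyldiphenylsilyl)oxy]pentan-2-yl]but-3-en-2-one (chelated enol form of the 2-acetyl aldehyde), via pyrrolidine enamine 7 (not isolated), via C-acetylated enamine 8 (not isolated)
Conditions: pyrrolidine, K2CO3, Et2O, 0 °C → rt; AcCl, Et3N, CH2Cl2, 0 °C → rt; 1 M HCl, THF, rt
Reagents that add atoms: water (O)
Why: Stork enamine acylation: the enamine is nucleophilic only at C5, the single α-carbon, and acylation forms the C5–C10 bond. Dilute acid hydrolyses the push–pull enaminone at the former aldehyde carbon, and the product rests as the hydrogen-bonded enol, so C5 is not a stereocentre.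

Step 5
Reactants: 9 (3Z)-4-hydroxy-3-[(2S)-5-[(tert-butyldiphenylsilyl)oxy]pentan-2-yl]but-3-en-2-one
Product: 10 (1E,3S)-2-acetyl-6-[(tert-butyldiphenylsilyl)oxy]-3-methylhex-1-en-1-yl acetate
Conditions: Ac2O, Et3N, DMAP (cat.), CH2Cl2, 0 °C → rt
Reagents that add atoms: acetic anhydride (CC(=O)OC(C)=O)
Why: O-Acetylation of the hydroxymethylene enol at its unhindered oxygen gives a vinylogous anhydride. Under DMAP, reversible addition–elimination should settle it as the E isomer, with the acetoxy group anti to the ketone (opposed dipoles) and syn to the C4–H.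

Step 6
Reactants: 10 (1E,3S)-2-acetyl-6-[(tert-butyldiphenylsilyl)oxy]-3-methylhex-1-en-1-yl acetate
Product: 11 (1E,3S)-6-[(tert-butyldiphenylsilyl)oxy]-3-methyl-2-{1-[(trifluoromethanesulfonyl)oxy]ethenyl}hex-1-en-1-yl acetate
Conditions: KHMDS, PhNTf2, THF, −78 °C (base added last)
Reagents that add atoms: N-phenylbis(trifluoromethanesulfonimide) (O=S(=O)(N(c1ccccc1)S(=O)(=O)C(F)(F)F)C(F)(F)F)
Why: Enol triflate formation: the methyl group is the only enolisable position of the ketone, so deprotonation and O-sulfonylation of the cross-conjugated enolate give the 2-triflyloxy diene. With the triflating agent present at −78 °C the hindered amide should not attack the enol acetate, and the C5=C6 geometry is not involved.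

Step 7
Reactants: 12 4-methoxybenzyl alcohol; 13 tributyl(iodomethyl)stannane
Product: 14 tributyl{[(4-methoxyphenyl)methoxy]methyl}stannane
Conditions: NaH, THF/DMF, 0 °C → rt
Reagents that add atoms: none
Why: Williamson ether synthesis; the primary iodide next to tin is a good SN2 electrophile for the sodium alkoxide.

Step 8
Reactants: 11 (1E,3S)-6-[(tert-butyldiphenylsilyl)oxy]-3-methyl-2-{1-[(trifluoromethanesulfonyl)oxy]ethenyl}hex-1-en-1-yl acetate; 14 tributyl{[(4-methoxyphenyl)methoxy]methyl}stannane
Product: 15 (1E,3S)-6-[(tert-butyldiphenylsilyl)oxy]-2-{3-[(4-methoxyphenyl)methoxy]prop-1-en-2-yl}-3-methylhex-1-en-1-yl acetate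
Conditions: Pd(PPh3)4 (10 mol%), LiCl, CuI (cat.), 1,4-dioxane, 80 °C
Reagents that add atoms: none
Why: Stille coupling of an alkenyl triflate with an α-alkoxymethylstannane forms the C10–C14 bond; the oxygen-substituted methyl group transfers in preference to butyl. The conditions are neutral, so the enol acetate and its E geometry should be kept.

Step 9
Reactants: 16 but-3-yn-2-ol (racemic)
Product: 17 (3E)-4-(4,4,5,5-tetramethyl-1,3,2-dioxaborolan-2-yl)but-3-en-2-ol (racemic)
Conditions: B2pin2, CuCl (5 mol%), Xantphos (5 mol%), NaOt-Bu (10 mol%), MeOH, THF, rt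
Reagents that add atoms: bis(pinacolato)diboron (CC1(C)OB(OC1(C)C)B1OC(C)(C)C(C)(C)O1)
Why: Copper-catalysed formal hydroboration: syn borylcupration of the terminal alkyne puts boron on the terminal carbon, and methanolysis of the C–Cu bond with retention gives the E alkenylboronate. A free hydroxyl is tolerated.

Step 10
Reactants: 17 (3E)-4-(4,4,5,5-tetramethyl-1,3,2-dioxaborolan-2-yl)but-3-en-2-ol
Product: 18 (3E)-4-(4,4,5,5-tetramethyl-1,3,2-dioxaborolan-2-yl)but-3-en-2-one
Conditions: DMP, NaHCO3, CH2Cl2, 0 °C → rt
Reagents that add atoms: none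
Why: Dess–Martin oxidation of a secondary allylic alcohol; pinacol alkenylboronates tolerate the hypervalent iodine oxidant, and the alkene geometry is not affected.

Step 11
Reactants: 15 (1E,3S)-6-[(tert-butyldiphenylsilyl)oxy]-2-{3-[(4-methoxyphenyl)methoxy]prop-1-en-2-yl}-3-methylhex-1-en-1-yl acetate; 18 (3E)-4-(4,4,5,5-tetramethyl-1,3,2-dioxaborolan-2-yl)but-3-en-2-one
Product: 19 (1S,5R,6S)-6-acetyl-2-[(2S)-5-[(tert-butyldiphenylsilyl)oxy]pentan-2-yl]-3-{[(4-methoxyphenyl)methoxy]methyl}-5-(4,4,5,5-tetramethyl-1,3,2-dioxaborolan-2-yl)cyclohex-2-en-1-yl acetate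
Conditions: 3,3-diphenyl-1-(o-tolyl)tetrahydro-1H,3H-pyrrolo[1,2-c][1,3,2]oxazaborole (20 mol%, used as whichever enantiomer delivers 19), Tf2NH (18 mol%), 18 (2.5 equiv), CH2Cl2, −78 → −20 °C
Reagents that add atoms: none
Why: The N-protonated oxazaborolidine binds the acetyl oxygen of 18 and lowers its LUMO, and 15 then adds in one concerted, asynchronous, suprafacial [4+2] event in which the C8–C9 bond runs ahead of the C6–C7 bond. The closest known reaction type is the chiral oxazaborolidinium-catalysed Diels–Alder reaction of acyclic enones and acrylates, together with the use of 3-borylpropenoyl dienophiles as masked β-hydroxy enones. The six-membered ring closes by this single cycloaddition, both σ-bonds forming on one face of each partner, and the central bond of the diene becomes the tetrasubstituted C5=C10 alkene. C7 is set by the catalyst, whose aryl group covers one face of the bound enone so that C6 attacks the re face of C7. C8 follows from C7 because the E geometry of 18 is transferred suprafacially, which puts boron trans to the acetyl group. C6 follows from the endo position of the Lewis-acid-bound acetyl group together with the E enol acetate of 15, which puts the acetate cis to the acetyl group. The step needs ortho regiochemistry, secured by the 1-acetoxy donor and the C10 substituent, which both enlarge the coefficient at C9 against the weaker opposing effect of the C5 alkyl group; it also needs endo selectivity, supplied by the activated carbonyl, and addition to one diene face. The C4 centre should hold its hydrogen in the diene plane toward the acetoxy group, so its methyl and methylene arms distinguish the diene faces only weakly and the catalyst should dominate.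

Step 12
Reactants: 19 (1S,5R,6S)-6-acetyl-2-[(2S)-5-[(tert-butyldiphenylsilyl)oxy]pentan-2-yl]-3-{[(4-methoxyphenyl)methoxy]methyl}-5-(4,4,5,5-tetramethyl-1,3,2-dioxaborolan-2-yl)cyclohex-2-en-1-yl acetate
Product: 20 (1S,5R,6S)-2-[(2S)-5-[(tert-butyldiphenylsilyl)oxy]pentan-2-yl]-3-{[(4-methoxyphenyl)methoxy]methyl}-5-(4,4,5,5-tetramethyl-1,3,2-dioxaborolan-2-yl)-6-{1-[(trifluoromethanesulfonyl)oxy]ethenyl}cyclohex-2-en-1-yl acetate
Conditions: KHMDS, PhNTf2, THF, −78 °C (base added last)
Reagents that add atoms: N-phenylbis(trifluoromethanesulfonimide) (O=S(=O)(N(c1ccccc1)S(=O)(=O)C(F)(F)F)C(F)(F)F)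
Why: Kinetic enol triflate formation: the hindered amide removes a proton from the unhindered C13 methyl and not from the flanked C7 methine, and the enolate is sulfonylated as it forms. Converting the ketone at this stage removes the acidic C7–H before any aqueous base is used, so the C6 acetate can no longer be lost by E1cB elimination.

Step 13
Reactants: 20 (1S,5R,6S)-2-[(2S)-5-[(tert-butyldiphenylsilyl)oxy]pentan-2-yl]-3-{[(4-methoxyphenyl)methoxy]methyl}-5-(4,4,5,5-tetramethyl-1,3,2-dioxaborolan-2-yl)-6-{1-[(trifluoromethanesulfonyl)oxy]ethenyl}cyclohex-2-en-1-yl acetate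
Product: 21 (1S,5R,6S)-2-[(2S)-5-[(tert-butyldiphenylsilyl)oxy]pentan-2-yl]-5-hydroxy-3-{[(4-methoxyphenyl)methoxy]methyl}-6-{1-[(trifluoromethanesulfonyl)oxy]ethenyl}cyclohex-2-en-1-yl acetate
Conditions: NaBO3·4H2O, THF/H2O, 0 °C → rt
Reagents that add atoms: sodium perborate ([Na+].[Na+].O[B-]1(O)OO[B-](O)(O)OO1)
Why: Oxidation of the secondary alkylboronate by 1,2-migration of C8 from boron to oxygen, which proceeds with retention and gives the C8 alcohol trans to the C7 substituent. Perborate is mild enough for the acetate and the alkenyl triflate, and the trans-1,3 arrangement of the C6 acetate and C8 hydroxyl disfavours acyl migration.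

Step 14
Reactants: 21 (1S,5R,6S)-2-[(2S)-5-[(tert-butyldiphenylsilyl)oxy]pentan-2-yl]-5-hydroxy-3-{[(4-methoxyphenyl)methoxy]methyl}-6-{1-[(trifluoromethanesulfonyl)oxy]ethenyl}cyclohex-2-en-1-yl acetate
Product: 22 (3aS,4S,7aR)-5-[(2S)-5-[(tert-butyldiphenylsilyl)oxy]pentan-2-yl]-6-{[(4-methoxyphenyl)methoxy]methyl}-3-methylidene-2-oxo-2,3,3a,4,7,7a-hexahydro-1-benzofuran-4-yl acetate
Conditions: Pd(PPh3)4 (10 mol%), CO (1 atm), Et3N, MeCN, 55 °C
Reagents that add atoms: carbon monoxide ([C-]#[O+])
Why: Palladium-catalysed carbonylative lactonisation: zerovalent palladium inserts into the alkenyl triflate, CO insertion gives an acyl-palladium species, and the C8 hydroxyl captures it to form the O–C12 and C12–C11 bonds. The tetrasubstituted allylic acetate is a poor ligand and should ionise far more slowly than the triflate reacts, and no stereocentre changes.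

Step 15
Reactants: 22 (3aS,4S,7aR)-5-[(2S)-5-[(tert-butyldiphenylsilyl)oxy]pentan-2-yl]-6-{[(4-methoxyphenyl)methoxy]methyl}-3-methylidene-2-oxo-2,3,3a,4,7,7a-hexahydro-1-benzofuran-4-yl acetate
Product: 23 (3aS,4S,7aR)-5-[(2S)-5-[(tert-butyldiphenylsilyl)oxy]pentan-2-yl]-6-(hydroxymethyl)-3-methylidene-2-oxo-2,3,3a,4,7,7a-hexahydro-1-benzofuran-4-yl acetate
Conditions: DDQ, CH2Cl2/pH 7 buffer, 0 °C
Reagents that add atoms: none
Why: Oxidative cleavage of the 4-methoxybenzyl ether by hydride abstraction and hydrolysis; the electron-poor alkenes, the silyl ether and the esters are inert to DDQ under buffered conditions.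

Step 16
Reactants: 23 (3aS,4S,7aR)-5-[(2S)-5-[(tert-butyldiphenylsilyl)oxy]pentan-2-yl]-6-(hydroxymethyl)-3-methylidene-2-oxo-2,3,3a,4,7,7a-hexahydro-1-benzofuran-4-yl acetate
Product: 24 [(3aS,4S,7aR)-4-acetoxy-5-[(2S)-5-[(tert-butyldiphenylsilyl)oxy]pentan-2-yl]-3-methylidene-2-oxo-2,3,3a,4,7,7a-hexahydro-1-benzofuran-6-yl]methyl 2-methylprop-2-enoate
Conditions: methacryloyl chloride, Et3N, DMAP (cat.), CH2Cl2, 0 °C
Reagents that add atoms: methacryloyl chloride (C=C(C)C(=O)Cl)
Why: Acylation of the only free hydroxyl, a primary allylic alcohol; reaction with the acid chloride at 0 °C should outpace acetyl migration from the C6 oxygen.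

Step 17
Reactants: 24 [(3aS,4S,7aR)-4-acetoxy-5-[(2S)-5-[(tert-butyldiphenylsilyl)oxy]pentan-2-yl]-3-methylidene-2-oxo-2,3,3a,4,7,7a-hexahydro-1-benzofuran-6-yl]methyl 2-methylprop-2-enoate
Product: 25 [(3aS,4S,7aR)-4-acetoxy-5-[(2S)-5-hydroxypentan-2-yl]-3-methylidene-2-oxo-2,3,3a,4,7,7a-hexahydro-1-benzofuran-6-yl]methyl 2-methylprop-2-enoate (CNP0114085.1)
Conditions: HF·pyridine, pyridine, THF, 0 °C → rt
Reagents that add atoms: none
Why: Fluoride-mediated cleavage of the primary silyl ether under buffered, weakly acidic conditions, which spare the acetate, the methacrylate and the methylene lactone; the released C1 hydroxyl is too remote from the esters to take up an acyl group.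

## Compound list

1 | (S)-citronellal | O=CC[C@@H](C)CCC=C(C)C | starting material
2 | (S)-citronellal dimethyl acetal [(6S)-8,8-dimethoxy-2,6-dimethyloct-2-ene] | COC(OC)C[C@@H](C)CCC=C(C)C | intermediate (not isolated)
3 | (4S)-6,6-dimethoxy-4-methylhexan-1-ol | COC(OC)C[C@@H](C)CCCO | intermediate
4 | tert-butyl{[(4S)-6,6-dimethoxy-4-methylhexyl]oxy}diphenylsilane | COC(OC)C[C@@H](C)CCCO[Si](c1ccccc1)(c1ccccc1)C(C)(C)C | intermediate
5 | (3S)-6-[(tert-butyldiphenylsilyl)oxy]-3-methylhexanal | O=CC[C@@H](C)CCCO[Si](c1ccccc1)(c1ccccc1)C(C)(C)C | intermediate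
6 | acetyl chloride | CC(=O)Cl | starting material
7 | 1-[(1E,3S)-6-[(tert-butyldiphenylsilyl)oxy]-3-methylhex-1-en-1-yl]pyrrolidine | C1CCN(C1)/C=C/[C@@H](C)CCCO[Si](c2ccccc2)(c2ccccc2)C(C)(C)C | intermediate (not isolated)
8 | (3E)-3-[(2S)-5-[(tert-butyldiphenylsilyl)oxy]pentan-2-yl]-4-(pyrrolidin-1-yl)but-3-en-2-one | CC(=O)/C(=C/N1CCCC1)[C@@H](C)CCCO[Si](c1ccccc1)(c1ccccc1)C(C)(C)C | intermediate (not isolated)
9 | (3Z)-4-hydroxy-3-[(2S)-5-[(tert-butyldiphenylsilyl)oxy]pentan-2-yl]but-3-en-2-one (enol form of the 2-acetyl aldehyde) | CC(=O)/C(=C\O)[C@@H](C)CCCO[Si](c1ccccc1)(c1ccccc1)C(C)(C)C | intermediate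
10 | (1E,3S)-2-acetyl-6-[(tert-butyldiphenylsilyl)oxy]-3-methylhex-1-en-1-yl acetate | CC(=O)O/C=C(\[C@@H](C)CCCO[Si](c1ccccc1)(c1ccccc1)C(C)(C)C)C(C)=O | intermediate
11 | (1E,3S)-6-[(tert-butyldiphenylsilyl)oxy]-3-methyl-2-{1-[(trifluoromethanesulfonyl)oxy]ethenyl}hex-1-en-1-yl acetate | CC(=O)O/C=C(\[C@@H](C)CCCO[Si](c1ccccc1)(c1ccccc1)C(C)(C)C)C(=C)OS(=O)(=O)C(F)(F)F | intermediate
12 | 4-methoxybenzyl alcohol | COc1ccc(CO)cc1 | starting material
13 | tributyl(iodomethyl)stannane | CCCC[Sn](CCCC)(CCCC)CI | starting material
14 | tributyl{[(4-methoxyphenyl)methoxy]methyl}stannane | CCCC[Sn](CCCC)(CCCC)COCc1ccc(OC)cc1 | intermediate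
15 | (1E,3S)-6-[(tert-butyldiphenylsilyl)oxy]-2-{3-[(4-methoxyphenyl)methoxy]prop-1-en-2-yl}-3-methylhex-1-en-1-yl acetate (diene, precursor of the key step) | CC(=O)O/C=C(\[C@@H](C)CCCO[Si](c1ccccc1)(c1ccccc1)C(C)(C)C)C(=C)COCc1ccc(OC)cc1 | intermediate
16 | but-3-yn-2-ol (racemic) | CC(O)C#C | starting material
17 | (3E)-4-(4,4,5,5-tetramethyl-1,3,2-dioxaborolan-2-yl)but-3-en-2-ol (racemic) | CC(O)/C=C/B1OC(C)(C)C(C)(C)O1 | intermediate
18 | (3E)-4-(4,4,5,5-tetramethyl-1,3,2-dioxaborolan-2-yl)but-3-en-2-one (dienophile) | CC(=O)/C=C/B1OC(C)(C)C(C)(C)O1 | intermediate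
19 | (1S,5R,6S)-6-acetyl-2-[(2S)-5-[(tert-butyldiphenylsilyl)oxy]pentan-2-yl]-3-{[(4-methoxyphenyl)methoxy]methyl}-5-(4,4,5,5-tetramethyl-1,3,2-dioxaborolan-2-yl)cyclohex-2-en-1-yl acetate (product of the key step) | COc1ccc(COCC2=C([C@@H](C)CCCO[Si](c3ccccc3)(c3ccccc3)C(C)(C)C)[C@@H](OC(C)=O)[C@@H](C(C)=O)[C@H](B3OC(C)(C)C(C)(C)O3)C2)cc1 | intermediate
20 | (1S,5R,6S)-2-[(2S)-5-[(tert-butyldiphenylsilyl)oxy]pentan-2-yl]-3-{[(4-methoxyphenyl)methoxy]methyl}-5-(4,4,5,5-tetramethyl-1,3,2-dioxaborolan-2-yl)-6-{1-[(trifluoromethanesulfonyl)oxy]ethenyl}cyclohex-2-en-1-yl acetate | COc1ccc(COCC2=C([C@@H](C)CCCO[Si](c3ccccc3)(c3ccccc3)C(C)(C)C)[C@@H](OC(C)=O)[C@@H](C(=C)OS(=O)(=O)C(F)(F)F)[C@H](B3OC(C)(C)C(C)(C)O3)C2)cc1 | intermediate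
21 | (1S,5R,6S)-2-[(2S)-5-[(tert-butyldiphenylsilyl)oxy]pentan-2-yl]-5-hydroxy-3-{[(4-methoxyphenyl)methoxy]methyl}-6-{1-[(trifluoromethanesulfonyl)oxy]ethenyl}cyclohex-2-en-1-yl acetate | COc1ccc(COCC2=C([C@@H](C)CCCO[Si](c3ccccc3)(c3ccccc3)C(C)(C)C)[C@@H](OC(C)=O)[C@@H](C(=C)OS(=O)(=O)C(F)(F)F)[C@H](O)C2)cc1 | intermediate
22 | (3aS,4S,7aR)-5-[(2S)-5-[(tert-butyldiphenylsilyl)oxy]pentan-2-yl]-6-{[(4-methoxyphenyl)methoxy]methyl}-3-methylidene-2-oxo-2,3,3a,4,7,7a-hexahydro-1-benzofuran-4-yl acetate | COc1ccc(COCC2=C([C@@H](C)CCCO[Si](c3ccccc3)(c3ccccc3)C(C)(C)C)[C@@H](OC(C)=O)[C@H]3C(=C)C(=O)O[C@@H]3C2)cc1 | intermediate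
23 | (3aS,4S,7aR)-5-[(2S)-5-[(tert-butyldiphenylsilyl)oxy]pentan-2-yl]-6-(hydroxymethyl)-3-methylidene-2-oxo-2,3,3a,4,7,7a-hexahydro-1-benzofuran-4-yl acetate | OCC1=C([C@@H](C)CCCO[Si](c2ccccc2)(c2ccccc2)C(C)(C)C)[C@@H](OC(C)=O)[C@H]2C(=C)C(=O)O[C@@H]2C1 | intermediate
24 | [(3aS,4S,7aR)-4-acetoxy-5-[(2S)-5-[(tert-butyldiphenylsilyl)oxy]pentan-2-yl]-3-methylidene-2-oxo-2,3,3a,4,7,7a-hexahydro-1-benzofuran-6-yl]methyl 2-methylprop-2-enoate | C=C(C)C(=O)OCC1=C([C@@H](C)CCCO[Si](c2ccccc2)(c2ccccc2)C(C)(C)C)[C@@H](OC(C)=O)[C@H]2C(=C)C(=O)O[C@@H]2C1 | intermediate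
25 | [(3aS,4S,7aR)-4-acetoxy-5-[(2S)-5-hydroxypentan-2-yl]-3-methylidene-2-oxo-2,3,3a,4,7,7a-hexahydro-1-benzofuran-6-yl]methyl 2-methylprop-2-enoate (CNP0114085.1) | C=C(C)C(=O)OCC1=C([C@@H](C)CCCO)[C@@H](OC(C)=O)[C@H]2C(=C)C(=O)O[C@@H]2C1 | target

## Step count and risks

Total step count: 17. Longest linear sequence: 14 steps (steps 1–6, 8, 11–17). Steps 7, 9 and 10 make the two side fragments.

Least certain steps:

Step 11 (key step). The hindered 2,3-disubstituted acetoxy diene may reach the reactive s-cis geometry too slowly, so that acid-promoted loss of the enol acetate or the benzylic ether competes with cycloaddition. A mismatched influence of C4 or leakage to the exo mode could also erode the selectivity. The fallback sets out from 15 and comes back at 19 by a change of activation mode and of dienophile. Iminium-ion catalysis with a chiral 5-benzyl-2,2,3-trimethylimidazolidin-4-one hydrochloride (the enantiomer that leaves the re face of C7 open) would join 15 with the smaller and more electrophilic aldehyde (2E)-3-(4,4,5,5-tetramethyl-1,3,2-dioxaborolan-2-yl)prop-2-enal F1. This should give the C7-formyl cycloadduct F2, by the known organocatalytic Diels–Alder reaction of enals with 1-acetoxy dienes. Chemoselective methyl addition with MeTi(Oi-Pr)3 would then give the C7 (1-hydroxyethyl) compound F3, and Dess–Martin oxidation would return the methyl ketone 19.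

Step 4. Triethylamine may dehydrohalogenate acetyl chloride to ketene, which adds to the enamine in a [2+2] sense, and the aldehyde may self-condense during enamine formation; both divert material from C-acylation. The fallback sets out from 5 and comes back at 9 through aza-enolate chemistry. Condensation with cyclohexylamine gives the N-cyclohexyl imine F4, deprotonation with LDA and acylation with N-methoxy-N-methylacetamide give the N-cyclohexyl enaminone F5, and aqueous oxalic acid hydrolyses it to 9.

Step 8. The sp3 alkoxymethyl group of an ether-type stannane may transfer slowly, so that butyl transfer or thermal degradation of the dienyl triflate takes over. The fallback sets out from 11 and comes back at 15. Coupling under the same palladium catalysis with (tributylstannyl)methanol, whose free hydroxyl assists transmetalation, gives the dienyl alcohol F6. This is then etherified under non-basic conditions with 4-methoxybenzyl 2,2,2-trichloroacetimidate and catalytic La(OTf)3.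

Step 12. The potassium enolate may be held as a cyclic boronate complex by the neighbouring boron and resist O-sulfonylation, or competing deprotonation at C7 may trigger E1cB loss of the C6 acetate. The fallback sets out from 19 and comes back at 21 by changing the order of events, so that no enolate is formed next to boron. Oxidation with H2O2 in pH 7 phosphate buffer gives the β-hydroxy ketone F7, and TESOTf with 2,6-lutidine gives its C8 triethylsilyl ether F8. KHMDS and PhNTf2 at −78 °C then give the silyl-protected enol triflate F9, and brief treatment with HF·pyridine at 0 °C removes the triethylsilyl group selectively to give 21.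

Step 14. Capture of the acyl-palladium species by the C8 hydroxyl to close the trans-fused ring may be slow, which allows reduction or hydrolysis of the acyl intermediate; ionisation of the C6 allylic acetate by zerovalent palladium may also compete. The fallback sets out from 21 and comes back at 22 without carbon monoxide. Stille hydroxymethylation with (tributylstannyl)methanol gives the 2-methylidene-1,4-diol F10, and MnO2 oxidises its allylic primary alcohol to the enal, which closes to the lactol and is oxidised further to the lactone 22.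

## Further compounds

F1 | step 11 | (2E)-3-(4,4,5,5-tetramethyl-1,3,2-dioxaborolan-2-yl)prop-2-enal | O=C/C=C/B1OC(C)(C)C(C)(C)O1
F2 | step 11 | C7-formyl analogue of 19: (1S,5R,6S)-2-[(2S)-5-[(tert-butyldiphenylsilyl)oxy]pentan-2-yl]-6-formyl-3-{[(4-methoxyphenyl)methoxy]methyl}-5-(4,4,5,5-tetramethyl-1,3,2-dioxaborolan-2-yl)cyclohex-2-en-1-yl acetate | COc1ccc(COCC2=C([C@@H](C)CCCO[Si](c3ccccc3)(c3ccccc3)C(C)(C)C)[C@@H](OC(C)=O)[C@@H](C=O)[C@H](B3OC(C)(C)C(C)(C)O3)C2)cc1
F3 | step 11 | C7 (1-hydroxyethyl) analogue of 19 (mixture of carbinol epimers) | COc1ccc(COCC2=C([C@@H](C)CCCO[Si](c3ccccc3)(c3ccccc3)C(C)(C)C)[C@@H](OC(C)=O)[C@@H](C(C)O)[C@H](B3OC(C)(C)C(C)(C)O3)C2)cc1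
F4 | step 4 | (E)-N-cyclohexyl imine of 5 | C1CCCCC1/N=C/C[C@@H](C)CCCO[Si](c1ccccc1)(c1ccccc1)C(C)(C)C
F5 | step 4 | (3Z)-4-(cyclohexylamino)-3-[(2S)-5-[(tert-butyldiphenylsilyl)oxy]pentan-2-yl]but-3-en-2-one | CC(=O)/C(=C\NC1CCCCC1)[C@@H](C)CCCO[Si](c1ccccc1)(c1ccccc1)C(C)(C)C
F6 | step 8 | (1E,3S)-6-[(tert-butyldiphenylsilyl)oxy]-2-(3-hydroxyprop-1-en-2-yl)-3-methylhex-1-en-1-yl acetate | CC(=O)O/C=C(\[C@@H](C)CCCO[Si](c1ccccc1)(c1ccccc1)C(C)(C)C)C(=C)CO
F7 | step 12 | C8 alcohol of 19 (6-acetyl-5-hydroxy compound) | COc1ccc(COCC2=C([C@@H](C)CCCO[Si](c3ccccc3)(c3ccccc3)C(C)(C)C)[C@@H](OC(C)=O)[C@@H](C(C)=O)[C@H](O)C2)cc1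
F8 | step 12 | C8 triethylsilyl ether of F7 | COc1ccc(COCC2=C([C@@H](C)CCCO[Si](c3ccccc3)(c3ccccc3)C(C)(C)C)[C@@H](OC(C)=O)[C@@H](C(C)=O)[C@H](O[Si](CC)(CC)CC)C2)cc1
F9 | step 12 | C8 triethylsilyl ether of 21 | COc1ccc(COCC2=C([C@@H](C)CCCO[Si](c3ccccc3)(c3ccccc3)C(C)(C)C)[C@@H](OC(C)=O)[C@@H](C(=C)OS(=O)(=O)C(F)(F)F)[C@H](O[Si](CC)(CC)CC)C2)cc1
F10 | step 14 | C7 (3-hydroxyprop-1-en-2-yl), C8 hydroxy diol | COc1ccc(COCC2=C([C@@H](C)CCCO[Si](c3ccccc3)(c3ccccc3)C(C)(C)C)[C@@H](OC(C)=O)[C@@H](C(=C)CO)[C@H](O)C2)cc1
A1 | alternative 1 | C1 tert-butyldimethylsilyl ether of 25 | C=C(C)C(=O)OCC1=C([C@@H](C)CCCO[Si](C)(C)C(C)(C)C)[C@@H](OC(C)=O)[C@H]2C(=C)C(=O)O[C@@H]2C1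
A2 | alternative 1 | trans C7-ethynyl C8-hydroxy cyclohexene carrying the C6 acetate, the C14 methacrylate and the C1 silyl ether | C=C(C)C(=O)OCC1=C([C@@H](C)CCCO[Si](C)(C)C(C)(C)C)[C@@H](OC(C)=O)[C@@H](C#C)[C@H](O)C1
A3 | alternative 2 | 2,3-disubstituted cyclohex-2-enone with silicon on C10, the side chain on C5 and the C7/C8 pair | C[Si](C)(C)C1=C([C@@H](C)CCCO[Si](C)(C)C(C)(C)C)C(=O)[C@@H](CC(=O)OC(C)(C)C)[C@H](OCc2ccccc2)C1
A4 | alternative 2 | trans tert-butyl 2-[2-(benzyloxy)-4-oxocyclobutyl]acetate | O=C1[C@@H](CC(=O)OC(C)(C)C)[C@H](OCc2ccccc2)C1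
A5 | alternative 2 | tert-butyldimethyl{[(4S)-4-methyl-6-(trimethylsilyl)hex-5-yn-1-yl]oxy}silane | C[Si](C)(C)C#C[C@@H](C)CCCO[Si](C)(C)C(C)(C)C
A6 | alternative 3 | ethyl cyclohexenecarboxylate with the C6 ether, C7 chain and C8 nitro group | CCOC(=O)C1=C([C@@H](C)CCCO[Si](c2ccccc2)(c2ccccc2)C(C)(C)C)[C@@H](OCc2ccc(OC)cc2)[C@@H](CCO[Si](C)(C)C(C)(C)C)[C@H]([N+](=O)[O-])C1
A7 | alternative 3 | γ-nitro ketone with the C5 carbonyl, C6 4-methoxybenzyl ether and C7 silyloxyethyl chain | O=C([C@@H](C)CCCO[Si](c1ccccc1)(c1ccccc1)C(C)(C)C)[C@@H](OCc1ccc(OC)cc1)[C@@H](CCO[Si](C)(C)C(C)(C)C)C[N+](=O)[O-]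
A8 | alternative 3 | ethyl 2-(diethoxyphosphoryl)prop-2-enoate | C=C(C(=O)OCC)P(=O)(OCC)OCC
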